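## The problem

The target is a germacranolide; germacrane locants C1–C15 are used throughout. A ten-membered carbocycle C1–C10 carries a cis-fused α-methylene-γ-butyrolactone across C6–C7 (ring oxygen on C6, carbonyl C12, methylene C13 on C11), a cis-epoxide across C1–C10, a Z trisubstituted alkene C4=C5, a free allylic hydroxyl at C3 and an isobutyrate at C8. Six stereocenters must be set: the contiguous triad C6, C7, C8, the quaternary epoxide carbon C10, and C1 and C3, which are 1,3-related across the C2 methylene. C10 is the natural anchor, because it is quaternary, oxygenated and available from the chiral pool; it can control C1, an oxygen on C1 can direct a hydride to C3, and C8, set on its own, can steer C7 and C6 when the lactone is built. A ten-membered ring is costly to close, so the closure must be intramolecular and must tolerate strain. The methylene lactone is a Michael acceptor and a dipolarophile, the epoxide opens transannularly under acid, the isobutyrate can migrate or hydrolyse under base, and the Z alkene with its allylic oxygen isomerises easily; none of these should meet rough conditions late. The enabling feature is the 1,3-relation of the C3 hydroxyl and the C1 epoxide oxygen across C2: it is the imprint of an isoxazoline spanning C1–C2–C3, so a nitrile oxide at C3 adding to a C1=C2 vinyl group on C10 closes the carbocycle, and that vinyl carbinol is the head of linalool.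

## Retrosynthesis

**Unmasking the methylene lactone (31 from 30 from 29).** The C11=C13 bond is disconnected first, by adding benzenesulfenic acid across it: target 31 comes from sulfoxide 30 and this from sulfide 29. A free methylene lactone would be a second dipolarophile in the ring closure and an acceptor for fluoride, thiolate and alkoxide in the end game, so it is carried masked. The precursor differs only by the mask. The forward steps must be neutral: periodate oxidation at sulfur, then thermal syn-elimination, for which H11 is the only β-hydrogen.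

**Epoxide by displacement (29 from 27 via 28, 27 from 26, 26 from 25).** The epoxide is cut at its C1–O bond, leaving the oxygen on C10. Closing it by displacement, not by epoxidising a C1=C10 alkene, ties its configuration to two carbinol centers (C10 from the pool, C1 from the cycloaddition). It does not depend on the conformation of a cyclodecadiene that also holds an allylic alcohol. The precursor 25 is an anti-1,3-diol with the C10 oxygen still silylated. The forward steps ask for kinetic silylation of the less hindered allylic C3 hydroxyl (26), sulfonylation of the hindered C1 hydroxyl (27), and a fluoride step that frees the C10 alkoxide (28) and lets it close with inversion at C1.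

**C3 carbinol and the masked aldol (25 from 24 from 23).** The C3–H bond is cut back to enone 24, and the β-hydroxy ketone is recognised as the opened form of isoxazoline 23 (N–O and C=N cleaved). A direct aldol closure between C2 and C1 would be reversible and would not control C1. The isoxazoline forms irreversibly and stores both oxygens. The forward steps need an N–O cleavage that spares the sulfide and avoids retro-aldol, then hydride delivery from the C1 hydroxyl to give the 1,3-anti diol.

**Key disconnection (23 from 22 from 21).** The C2–C3 and O–C1 bonds are cut together, giving nitrile oxide 22 and, one dehydration back, nitro diene 21. Against cuts at C5–C6 or C6–C7, this one leaves the lactone and the stereotriad intact and puts the only new stereocenter (C1) next to C10. The precursor is acyclic apart from the lactone, with five stereocenters and no medium ring. The forward reaction must deliver oxygen to C1 and carbon to C2, attack the face of the vinyl group that places the new C–O bond anti to the C10 oxygen, and beat dimerisation.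

**Nitro group and C8 ester (21 from 19 via 20, 19 from 18, 18 from 17, 17 from 16).** The C3–N bond is cut to allylic iodide 20 and chloride 19; the C8 ester is cut to alcohol 18, which comes from bis-silyl ether 17, and 17 from allylic alcohol 16. The order matters. The isobutyrate is put on while C3 is a chloride, so the primary allylic hydroxyl cannot compete, and before the acidic allylic nitro group exists, because acylating agents and base would turn a nitronate into the nitrile oxide too early. The forward steps need an allylic chlorination without transposition, a steric discrimination between a secondary and a tertiary triethylsilyl ether, and C-selective attack of nitrite.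

**Lactone (16 from 15, 15 from 11 and 13 via 14, 13 from 12).** Thiophenol is removed from 16 to give methylene lactone 15. The C6–C7 bond and the lactone C–O bond of 15 are then cut to allylic bromide 11 and lactol 13, the ring-chain tautomer of the Z hydroxy enal, made from butenolide 12. One step forms the lactone, sets C6 and C7 and brings in the Z C4=C5 alkene, whose geometry is locked in the ring of 12. An aldol or conjugate-addition route to the lactone would have to differentiate two γ-oxygens (C6, C8) and would give the trans ring fusion more easily. The forward reaction must give the syn adduct (cis lactone) and the correct face relative to C8. C8 is therefore kept as a silyl ether: an ester there would be a leaving group δ to indium and could lactonise or migrate.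

**Allyl bromide and linalool (11 from 10, 10 from 8 and 9, 8 from 7, 7 from 6, 6 from 5, 5 from 3 via 4, 3 from 2, 2 from 1).** The bromide 11 is the transposed form of Morita–Baylis–Hillman adduct 10, cut at C7–C11 into aldehyde 8 and methyl acrylate 9. Aldehyde 8 is the selectively oxidised tris-silyl ether 7 of diol 6, which comes from aminoxy alcohol 5 and, through 4, from aldehyde 3 by catalyst-controlled α-oxygenation. Aldehyde 3 is the ozonolysis product of silyl ether 2 of (S)-linalool 1. Linalool supplies C7–C10, C1, C2 and C14 with C10 already in the required configuration. C8 is set by the catalyst alone, so its sense can be chosen independently of C10.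

## Roads not taken

**Alternative 1: glycol scission of a bicyclic diol.** Here the ring is not closed but uncovered. Pb(OAc)4 cleaves the bond between the two carbinol carbons (C3 and C8) of ring-fusion diol A2, two fused cyclohexenes derived from carvone. The product is the cyclodecadiene-3,8-dione A1, whose two ring alkenes become the Z C4=C5 and Z C1=C10 bonds.
- Merits: a fragmentation has no entropic penalty and needs no dilution, and both alkene geometries are correct by construction. In ring formation this road is more certain than the chosen one.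
- Weak points: A1 still lacks the configurations at C3 and C8 (two ketone reductions in a mobile ring, one ketone β,γ-unsaturated and prone to conjugation or transannular aldol). It also lacks the epoxide (face- and chemoselective epoxidation of C1=C10 beside C4=C5), the lactone (oxidation at C12) and the ester.
- Comparison: the chosen plan fixes C1, C3 and C10 by a chiral-pool center and two intramolecular events (cycloaddition, directed hydride delivery), and carries the lactone and the C8 ester into the ring closure already finished. Alternative 1 would have to settle the same centers by the conformational bias of a cyclodecadienedione.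

**Alternative 2: vinylchromium macrocyclisation at C3–C4.** The cut is C3–C4. In the forward step CrCl2 (divalent chromium) with catalytic NiCl2 (divalent nickel) converts the C4 vinyl iodide of seco-aldehyde A4 into a vinylchromium species that adds to the C3 aldehyde, giving the 1(10)-deoxy diene A3.
- Merits: the coupling tolerates the free methylene lactone and the ester, so no mask is needed. It creates the C3 carbinol in the closing step and is well established for medium rings. After ring closure it is shorter than the chosen plan.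
- Weak points: the C3 configuration rests only on the ring conformation in the addition. A3 lacks the epoxide, and a late epoxidation would have to choose C1=C10 over C4=C5, which carries the directing allylic hydroxyl, and leave the methylene lactone alone. Two Z trisubstituted alkenes and a Z vinyl iodide must be made stereoselectively in an open chain.
- Comparison: against the shorter end game of Alternative 2, the chosen plan needs no epoxidation, because the epoxide oxygen is the C10 oxygen of linalool, and it controls C3 through the C1 oxygen.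

Key step: step 16

Assumptions:
- (S)-Linalool is taken to be purchasable as a single enantiomer.
- Where a center is later destroyed (C7 of 10, C11 of 16 to 30, sulfur of 30), the mixture is carried on and one isomer or none is drawn.
- The CIP descriptor of C7 is S while C8 carries a silyl ether and R once C8 carries hydroxyl or ester; the spatial arrangement is the same.

## Route

Step 1
Reactants: 1 (S)-linalool
Product: 2 (3S)-3,7-dimethyl-3-(triethylsilyloxy)octa-1,6-diene
Conditions: TESOTf, 2,6-lutidine, CH2Cl2, −78 to 0 °C
Reagents that add atoms: triethylsilyl trifluoromethanesulfonate, CC[Si](CC)(CC)OS(=O)(=O)C(F)(F)F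
Why: Silyl ether formation with a silyl triflate and a hindered pyridine base protects the tertiary allylic alcohol without ionisation; the C10 center from the chiral pool is not touched.

Step 2
Reactants: 2 (3S)-3,7-dimethyl-3-(triethylsilyloxy)octa-1,6-diene
Product: 3 (4S)-4-methyl-4-(triethylsilyloxy)hex-5-enal
Conditions: O3, CH2Cl2/MeOH, pyridine, −78 °C, Sudan Red 7B end point; then Me2S, −78 °C to rt
Reagents that add atoms: ozone, [O-][O+]=O
Why: Chemoselective ozonolysis: the electron-rich trisubstituted alkene should react well before the vinyl group, which is deactivated by the allylic C–O bond, and the dye end point guards against over-oxidation.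

Step 3
Reactants: 3 (4S)-4-methyl-4-(triethylsilyloxy)hex-5-enal
Product: 5 (2R,4S)-2-(anilinooxy)-4-methyl-4-(triethylsilyloxy)hex-5-en-1-ol, via anilinooxy aldehyde 4 (not isolated)
Conditions: PhNO, L-proline (20 mol %), CHCl3, 4 °C; then NaBH4, EtOH, 0 °C
Reagents that add atoms: nitrosobenzene, O=Nc1ccccc1
Why: Proline-catalysed α-aminoxylation (O-selective nitroso aldol through the enamine): L-proline should deliver oxygen to the face that gives the R center at C8, independently of the remote C10 center. Immediate borohydride reduction prevents epimerisation of the α-oxy aldehyde.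

Step 4
Reactants: 5 (2R,4S)-2-(anilinooxy)-4-methyl-4-(triethylsilyloxy)hex-5-en-1-ol
Product: 6 (2R,4S)-4-methyl-4-(triethylsilyloxy)hex-5-ene-1,2-diol
Conditions: Zn dust, AcOH, THF, rt
Reagents that add atoms: none
Why: Reductive N–O cleavage by zinc in acetic acid frees the C8 hydroxyl; alkene and tertiary silyl ether should be inert, and the C8–O bond is not broken.

Step 5
Reactants: 6 (2R,4S)-4-methyl-4-(triethylsilyloxy)hex-5-ene-1,2-diol
Product: 7 (2R,4S)-4-methyl-1,2,4-tris(triethylsilyloxy)hex-5-ene
Conditions: TESCl, imidazole, DMAP (cat.), DMF, 0 °C to rt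
Reagents that add atoms: chlorotriethylsilane, CC[Si](Cl)(CC)CC
Why: Exhaustive silyl ether formation at the primary and secondary hydroxyls prepares the selective oxidative unmasking of C7.

Step 6
Reactants: 7 (2R,4S)-4-methyl-1,2,4-tris(triethylsilyloxy)hex-5-ene
Product: 8 (2R,4S)-4-methyl-2,4-bis(triethylsilyloxy)hex-5-enal
Conditions: (COCl)2, DMSO, CH2Cl2, −78 to −40 °C; then Et3N, −78 to 0 °C
Reagents that add atoms: none
Why: Swern oxidation of a primary triethylsilyl ether: the chlorosulfonium reagent cleaves the unhindered primary Si–O bond and oxidises it in the same flask, while secondary and tertiary silyl ethers should survive at low temperature. α-Silyloxy aldehydes are normally configurationally stable under these conditions.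

Step 7
Reactants: 8 (2R,4S)-4-methyl-2,4-bis(triethylsilyloxy)hex-5-enal; 9 methyl acrylate
Product: 10 methyl (4R,6S)-3-hydroxy-6-methyl-2-methylidene-4,6-bis(triethylsilyloxy)oct-7-enoate (both C3 epimers)
Conditions: DABCO (1 equiv), 9 (neat, excess), rt
Reagents that add atoms: none
Why: Morita–Baylis–Hillman reaction: the amine–acrylate zwitterion adds to the aldehyde, which is activated by its α-oxygen, and forms the C7–C11 bond. The new carbinol configuration is irrelevant because C7 becomes sp2 in step 8.

Step 8
Reactants: 10 methyl (4R,6S)-3-hydroxy-6-methyl-2-methylidene-4,6-bis(triethylsilyloxy)oct-7-enoate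
Product: 11 methyl (2Z,4R,6S)-2-(bromomethyl)-6-methyl-4,6-bis(triethylsilyloxy)octa-2,7-dienoate
Conditions: NBS, Me2S, CH2Cl2, 0 °C to rt
Reagents that add atoms: N-bromosuccinimide, O=C1CCC(=O)N1Br
Why: Bromodimethylsulfonium activation of the allylic alcohol and SN2' attack of bromide at C13 converts Morita–Baylis–Hillman adducts into 2-(bromomethyl)alk-2-enoates. The thermodynamically preferred Z isomer, with C8 cis to the bromomethyl group, should result.

Step 9
Reactants: 12 4-methylfuran-2(5H)-one
Product: 13 4-methyl-2,5-dihydrofuran-2-ol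
Conditions: iBu2AlH (1.05 equiv), CH2Cl2, −78 °C; aqueous potassium sodium tartrate; used crude
Reagents that add atoms: none
Why: Partial reduction of a lactone by iBu2AlH stops at the lactol at low temperature. The ring holds C3 and C6 cis on the C4=C5 bond, so the latent enal can only be Z.

Step 10
Reactants: 11 methyl (2Z,4R,6S)-2-(bromomethyl)-6-methyl-4,6-bis(triethylsilyloxy)octa-2,7-dienoate; 13 4-methyl-2,5-dihydrofuran-2-ol
Product: 15 (4S,5S)-5-[(1Z)-3-hydroxy-2-methylprop-1-en-1-yl]-4-[(1R,3S)-3-methyl-1,3-bis(triethylsilyloxy)pent-4-en-1-yl]-3-methylideneoxolan-2-one, via Barbier hydroxy ester 14 (not isolated)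
Conditions: In powder, 13 (excess), THF/H2O, rt; then PPTS (cat.), CH2Cl2, rt
Reagents that add atoms: none
Why: Indium Barbier 2-(alkoxycarbonyl)allylation of the open-chain enal form of the lactol, then acid-catalysed lactonisation: the allylindium reacts at its γ-carbon (C7) through a closed chair, and because C8 is cis to the metallated methylene the adduct is syn and lactonises to the cis C6–C7 lactone. Allylic 1,3-strain holds H8 in the alkene plane, so the aldehyde should enter anti to the C9 branch and on the side of the C8 oxygen, which can also coordinate indium; this sets C6 and C7 relative to 8R. Only the C6 hydroxyl can lactonise because the C8 oxygen is silylated.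

Step 11
Reactants: 15 (4S,5S)-5-[(1Z)-3-hydroxy-2-methylprop-1-en-1-yl]-4-[(1R,3S)-3-methyl-1,3-bis(triethylsilyloxy)pent-4-en-1-yl]-3-methylideneoxolan-2-one
Product: 16 (3S,4S,5S)-5-[(1Z)-3-hydroxy-2-methylprop-1-en-1-yl]-4-[(1R,3S)-3-methyl-1,3-bis(triethylsilyloxy)pent-4-en-1-yl]-3-[(phenylsulfanyl)methyl]oxolan-2-one
Conditions: PhSH, Et3N (cat.), CH2Cl2, 0 °C
Reagents that add atoms: thiophenol, Sc1ccccc1
Why: Amine-catalysed thia-Michael addition masks the methylene lactone, the only other dipolarophile and Michael acceptor. C11 should form mainly with the phenylthiomethyl group trans to the C7 side chain, and its configuration is immaterial because C11 returns to sp2.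

Step 12
Reactants: 16 (3S,4S,5S)-5-[(1Z)-3-hydroxy-2-methylprop-1-en-1-yl]-4-[(1R,3S)-3-methyl-1,3-bis(triethylsilyloxy)pent-4-en-1-yl]-3-[(phenylsulfanyl)methyl]oxolan-2-one
Product: 17 (3S,4S,5S)-5-[(1Z)-3-chloro-2-methylprop-1-en-1-yl]-4-[(1R,3S)-3-methyl-1,3-bis(triethylsilyloxy)pent-4-en-1-yl]-3-[(phenylsulfanyl)methyl]oxolan-2-one
Conditions: MsCl, LiCl, 2,4,6-collidine, DMF, 0 °C
Reagents that add atoms: lithium chloride, [Li+].[Cl-]
Why: Collington–Meyers chlorination (mesylate formed in situ, SN2 by chloride) converts the primary allylic alcohol into the chloride without allylic transposition or loss of the Z geometry.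

Step 13
Reactants: 17 (3S,4S,5S)-5-[(1Z)-3-chloro-2-methylprop-1-en-1-yl]-4-[(1R,3S)-3-methyl-1,3-bis(triethylsilyloxy)pent-4-en-1-yl]-3-[(phenylsulfanyl)methyl]oxolan-2-one
Product: 18 (3S,4R,5S)-5-[(1Z)-3-chloro-2-methylprop-1-en-1-yl]-4-[(1R,3S)-1-hydroxy-3-methyl-3-(triethylsilyloxy)pent-4-en-1-yl]-3-[(phenylsulfanyl)methyl]oxolan-2-one
Conditions: PPTS (cat.), MeOH/CH2Cl2, 0 °C
Reagents that add atoms: none
Why: Acid-catalysed methanolysis of silyl ethers is governed by steric access to silicon, so the secondary C8 ether should be cleaved well before the tertiary allylic C10 ether.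

Step 14
Reactants: 18 (3S,4R,5S)-5-[(1Z)-3-chloro-2-methylprop-1-en-1-yl]-4-[(1R,3S)-1-hydroxy-3-methyl-3-(triethylsilyloxy)pent-4-en-1-yl]-3-[(phenylsulfanyl)methyl]oxolan-2-one
Product: 19 (1R,3S)-1-{(2S,3R,4S)-2-[(1Z)-3-chloro-2-methylprop-1-en-1-yl]-5-oxo-4-[(phenylsulfanyl)methyl]oxolan-3-yl}-3-methyl-3-(triethylsilyloxy)pent-4-en-1-yl 2-methylpropanoate
Conditions: (iPrCO)2O, pyridine, DMAP (cat.), CH2Cl2, 0 °C
Reagents that add atoms: isobutyric anhydride, CC(C)C(=O)OC(=O)C(C)C
Why: DMAP-catalysed acylation of the only free hydroxyl installs the isobutyrate with retention at C8. C3 is a chloride and no acidic nitro group is present yet, so neither a second hydroxyl nor a nitronate competes.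

Step 15
Reactants: 19 (1R,3S)-1-{(2S,3R,4S)-2-[(1Z)-3-chloro-2-methylprop-1-en-1-yl]-5-oxo-4-[(phenylsulfanyl)methyl]oxolan-3-yl}-3-methyl-3-(triethylsilyloxy)pent-4-en-1-yl 2-methylpropanoate
Product: 21 (1R,3S)-3-methyl-1-{(2S,3R,4S)-2-[(1Z)-2-methyl-3-nitroprop-1-en-1-yl]-5-oxo-4-[(phenylsulfanyl)methyl]oxolan-3-yl}-3-(triethylsilyloxy)pent-4-en-1-yl 2-methylpropanoate, via allylic iodide 20 (not isolated)
Conditions: NaI, acetone, rt; then AgNO2, Et2O, 0 °C to rt, dark
Reagents that add atoms: sodium iodide (iodine of 20 only), [Na+].[I-]; silver nitrite, [Ag+].[O-]N=O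
Why: Finkelstein exchange followed by the Victor Meyer reaction: the soft primary allylic iodide should be displaced by silver nitrite mainly at nitrogen under non-basic, heterogeneous conditions that spare the Z alkene. The acidic allylic nitro compound is thus made last and used at once.

Step 16
Reactants: 21 (1R,3S)-3-methyl-1-{(2S,3R,4S)-2-[(1Z)-2-methyl-3-nitroprop-1-en-1-yl]-5-oxo-4-[(phenylsulfanyl)methyl]oxolan-3-yl}-3-(triethylsilyloxy)pent-4-en-1-yl 2-methylpropanoate
Product: 23 isoxazoline cycloadduct, (1S,6S,7R,8R,10S,11S,4Z)-8-(2-methylpropanoyloxy)-13-(phenylsulfanyl)-10-(triethylsilyloxy)-11,13-dihydrogermacr-4-en-12,6-olide bridged by C3=N–O–C1, via nitrile oxide 22 (not isolated)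
Conditions: PhNCO (4 equiv), Et3N (cat.), benzene, 70 °C, slow addition of 21, final concentration about 2 mM
Reagents that add atoms: none
Why: Triethylamine forms the nitronate of 21, which adds to phenyl isocyanate and loses phenylcarbamate to give nitrile oxide 22 (Mukaiyama dehydration); 22 then undergoes a concerted, asynchronous [3+2] cycloaddition with the C1=C2 vinyl group, carbon bonding to C2 and oxygen to C1. The closest known reaction type is the intramolecular nitrile oxide–alkene cycloaddition in its bridged mode, as used for medium and large carbocycles. The ten-membered carbocycle is closed by the C2–C3 bond in that bridged mode (attack on the terminal alkene carbon), and the isoxazoline is closed by the cycloaddition itself, C2–C3 and O–C1 being made together so that it spans C1–C2–C3. The new C1 center is controlled by C10: the silyloxy group takes the inside position when the tether leaves it free and otherwise the anti position, never the outside one facing the dipole oxygen, and in either case the new C1–O bond ends anti to the C10 oxygen, that is 1S. Oxygen at the substituted carbon is the normal orientation for a monosubstituted alkene and is reinforced because the reverse mode would force C–C bond formation next to the quaternary C10. Chemoselectivity rests on the sulfide mask and on the fact that the conjugated C4=C5 bond cannot reach the dipole. Ring closure must outrun furoxan formation, which slow addition at high dilution should secure, helped by the Z C4=C5 bond and the cis-lactone that hold C3 and the C7 side chain on the same side.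

Step 17
Reactants: 23 isoxazoline cycloadduct
Product: 24 (1S,6S,7R,8R,10S,11S,4Z)-1-hydroxy-8-(2-methylpropanoyloxy)-3-oxo-13-(phenylsulfanyl)-10-(triethylsilyloxy)-11,13-dihydrogermacr-4-en-12,6-olide
Conditions: Mo(CO)6, MeCN/H2O, 80 °C
Reagents that add atoms: water, O
Why: Reductive N–O cleavage of the isoxazoline by Mo(CO)6 and hydrolysis of the resulting β-hydroxy imine unveil the aldol: the C3 enone and the C1 hydroxyl, with C1 unchanged. The medium is close to neutral, which should limit retro-aldol and dehydration, and the aryl sulfide is not expected to react.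

Step 18
Reactants: 24 β-hydroxy enone
Product: 25 (1S,3S,6S,7R,8R,10S,11S,4Z)-1,3-dihydroxy-8-(2-methylpropanoyloxy)-13-(phenylsulfanyl)-10-(triethylsilyloxy)-11,13-dihydrogermacr-4-en-12,6-olide
Conditions: Me4NBH(OAc)3, MeCN/AcOH, −30 °C
Reagents that add atoms: none
Why: Evans–Saksena reduction: the C1 hydroxyl exchanges onto boron and delivers hydride intramolecularly to the C3 carbonyl (1,2-reduction of the enone) through a chair-like six-membered transition state, which should give the 1,3-anti diol, that is 3S.

Step 19
Reactants: 25 anti-1,3-diol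
Product: 26 (1S,3S,6S,7R,8R,10S,11S,4Z)-1-hydroxy-8-(2-methylpropanoyloxy)-13-(phenylsulfanyl)-3,10-bis(triethylsilyloxy)-11,13-dihydrogermacr-4-en-12,6-olide
Conditions: TESCl (1.1 equiv), imidazole, CH2Cl2, −40 to −20 °C
Reagents that add atoms: chlorotriethylsilane, CC[Si](Cl)(CC)CC
Why: Kinetic silyl ether formation should pick the allylic C3 hydroxyl over the C1 hydroxyl, which is flanked by the quaternary, silyloxy-bearing C10.

Step 20
Reactants: 26 C3 silyl ether
Product: 27 (1S,3S,6S,7R,8R,10S,11S,4Z)-1-(methanesulfonyloxy)-8-(2-methylpropanoyloxy)-13-(phenylsulfanyl)-3,10-bis(triethylsilyloxy)-11,13-dihydrogermacr-4-en-12,6-olide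
Conditions: MsCl, Et3N, DMAP (cat.), CH2Cl2, −20 to 0 °C
Reagents that add atoms: methanesulfonyl chloride, CS(=O)(=O)Cl
Why: Sulfonylation through sulfene accepts hindered secondary alcohols; the C1–O bond is not broken, so C1 keeps its configuration.

Step 21
Reactants: 27 C1 mesylate
Product: 29 (1R,3S,6S,7R,8R,10S,11S,4Z)-1,10-epoxy-3-hydroxy-8-(2-methylpropanoyloxy)-13-(phenylsulfanyl)-11,13-dihydrogermacr-4-en-12,6-olide, via hydroxy mesylate 28 (not isolated)
Conditions: Bu4NF, THF, 0 °C
Reagents that add atoms: none
Why: Fluoride desilylation frees the C3 and C10 oxygens, and the C10 alkoxide displaces the adjacent mesylate in an intramolecular SN2 reaction (3-exo-tet) with inversion at C1 (1S to 1R). This gives the cis-epoxide with C10 unchanged; three-membered ring closure should be faster than acyl transfer from C8.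

Step 22
Reactants: 29 epoxy sulfide
Product: 30 sulfoxide of 29 (both configurations at sulfur)
Conditions: NaIO4, MeOH/H2O, 0 °C
Reagents that add atoms: sodium periodate, [Na+].[O-]I(=O)(=O)=O
Why: Periodate oxidation of a sulfide stops at the sulfoxide and should not touch the alkene, epoxide, allylic alcohol or esters; there is no 1,2-diol to cleave.

Step 23
Reactants: 30 sulfoxide
Product: 31 target, (1R,3S,6S,7R,8R,10S,4Z)-1,10-epoxy-3-hydroxy-8-(2-methylpropanoyloxy)germacra-4,11(13)-dien-12,6-olide
Conditions: toluene, CaCO3, 100 °C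
Reagents that add atoms: none
Why: Thermal syn-elimination of the sulfoxide removes H11, the only β-hydrogen and one activated by the lactone carbonyl, together with benzenesulfenic acid, and regenerates the C11=C13 bond under neutral conditions.

## Compound list

1 | (S)-linalool, (3S)-3,7-dimethylocta-1,6-dien-3-ol | C=C[C@@](C)(O)CCC=C(C)C | starting material
2 | (3S)-3,7-dimethyl-3-(triethylsilyloxy)octa-1,6-diene | C=C[C@@](C)(O[Si](CC)(CC)CC)CCC=C(C)C | intermediate
3 | (4S)-4-methyl-4-(triethylsilyloxy)hex-5-enal | O=CCC[C@](C)(O[Si](CC)(CC)CC)C=C | intermediate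
4 | (2R,4S)-2-(anilinooxy)-4-methyl-4-(triethylsilyloxy)hex-5-enal | O=C[C@H](ONc1ccccc1)C[C@](C)(O[Si](CC)(CC)CC)C=C | intermediate (not isolated)
5 | (2R,4S)-2-(anilinooxy)-4-methyl-4-(triethylsilyloxy)hex-5-en-1-ol | OC[C@H](ONc1ccccc1)C[C@](C)(O[Si](CC)(CC)CC)C=C | intermediate
6 | (2R,4S)-4-methyl-4-(triethylsilyloxy)hex-5-ene-1,2-diol | OC[C@H](O)C[C@](C)(O[Si](CC)(CC)CC)C=C | intermediate
7 | (2R,4S)-4-methyl-1,2,4-tris(triethylsilyloxy)hex-5-ene | CC[Si](CC)(CC)OC[C@H](O[Si](CC)(CC)CC)C[C@](C)(O[Si](CC)(CC)CC)C=C | intermediate
8 | (2R,4S)-4-methyl-2,4-bis(triethylsilyloxy)hex-5-enal | O=C[C@H](O[Si](CC)(CC)CC)C[C@](C)(O[Si](CC)(CC)CC)C=C | intermediate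
9 | methyl acrylate | C=CC(=O)OC | starting material
10 | methyl (4R,6S)-3-hydroxy-6-methyl-2-methylidene-4,6-bis(triethylsilyloxy)oct-7-enoate, both C3 epimers | C=C(C(=O)OC)C(O)[C@H](O[Si](CC)(CC)CC)C[C@](C)(O[Si](CC)(CC)CC)C=C | intermediate
11 | methyl (2Z,4R,6S)-2-(bromomethyl)-6-methyl-4,6-bis(triethylsilyloxy)octa-2,7-dienoate | COC(=O)/C(CBr)=C/[C@H](O[Si](CC)(CC)CC)C[C@](C)(O[Si](CC)(CC)CC)C=C | intermediate
12 | 4-methylfuran-2(5H)-one | CC1=CC(=O)OC1 | starting material
13 | 4-methyl-2,5-dihydrofuran-2-ol (lactol, ring-chain tautomer of (2Z)-4-hydroxy-3-methylbut-2-enal) | CC1=CC(O)OC1 | intermediate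
14 | methyl (3S,4R,6S)-3-[(1S,2Z)-1,4-dihydroxy-3-methylbut-2-en-1-yl]-6-methyl-2-methylidene-4,6-bis(triethylsilyloxy)oct-7-enoate | COC(=O)C(=C)[C@@H]([C@@H](O)/C=C(/C)CO)[C@H](O[Si](CC)(CC)CC)C[C@](C)(O[Si](CC)(CC)CC)C=C | intermediate (not isolated)
15 | (4S,5S)-5-[(1Z)-3-hydroxy-2-methylprop-1-en-1-yl]-4-[(1R,3S)-3-methyl-1,3-bis(triethylsilyloxy)pent-4-en-1-yl]-3-methylideneoxolan-2-one (cis-lactone) | C=C1C(=O)O[C@@H](/C=C(/C)CO)[C@H]1[C@H](O[Si](CC)(CC)CC)C[C@](C)(O[Si](CC)(CC)CC)C=C | intermediate
16 | (3S,4S,5S)-5-[(1Z)-3-hydroxy-2-methylprop-1-en-1-yl]-4-[(1R,3S)-3-methyl-1,3-bis(triethylsilyloxy)pent-4-en-1-yl]-3-[(phenylsulfanyl)methyl]oxolan-2-one | O=C1O[C@@H](/C=C(/C)CO)[C@@H]([C@H](O[Si](CC)(CC)CC)C[C@](C)(O[Si](CC)(CC)CC)C=C)[C@@H]1CSc1ccccc1 | intermediate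
17 | (3S,4S,5S)-5-[(1Z)-3-chloro-2-methylprop-1-en-1-yl]-4-[(1R,3S)-3-methyl-1,3-bis(triethylsilyloxy)pent-4-en-1-yl]-3-[(phenylsulfanyl)methyl]oxolan-2-one | O=C1O[C@@H](/C=C(/C)CCl)[C@@H]([C@H](O[Si](CC)(CC)CC)C[C@](C)(O[Si](CC)(CC)CC)C=C)[C@@H]1CSc1ccccc1 | intermediate
18 | (3S,4R,5S)-5-[(1Z)-3-chloro-2-methylprop-1-en-1-yl]-4-[(1R,3S)-1-hydroxy-3-methyl-3-(triethylsilyloxy)pent-4-en-1-yl]-3-[(phenylsulfanyl)methyl]oxolan-2-one | O=C1O[C@@H](/C=C(/C)CCl)[C@@H]([C@H](O)C[C@](C)(O[Si](CC)(CC)CC)C=C)[C@@H]1CSc1ccccc1 | intermediate
19 | (1R,3S)-1-{(2S,3R,4S)-2-[(1Z)-3-chloro-2-methylprop-1-en-1-yl]-5-oxo-4-[(phenylsulfanyl)methyl]oxolan-3-yl}-3-methyl-3-(triethylsilyloxy)pent-4-en-1-yl 2-methylpropanoate | O=C1O[C@@H](/C=C(/C)CCl)[C@@H]([C@H](OC(=O)C(C)C)C[C@](C)(O[Si](CC)(CC)CC)C=C)[C@@H]1CSc1ccccc1 | intermediate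
20 | allylic iodide corresponding to 19 (C3 iodide) | O=C1O[C@@H](/C=C(/C)CI)[C@@H]([C@H](OC(=O)C(C)C)C[C@](C)(O[Si](CC)(CC)CC)C=C)[C@@H]1CSc1ccccc1 | intermediate (not isolated)
21 | (1R,3S)-3-methyl-1-{(2S,3R,4S)-2-[(1Z)-2-methyl-3-nitroprop-1-en-1-yl]-5-oxo-4-[(phenylsulfanyl)methyl]oxolan-3-yl}-3-(triethylsilyloxy)pent-4-en-1-yl 2-methylpropanoate (nitro diene) | O=C1O[C@@H](/C=C(/C)C[N+](=O)[O-])[C@@H]([C@H](OC(=O)C(C)C)C[C@](C)(O[Si](CC)(CC)CC)C=C)[C@@H]1CSc1ccccc1 | intermediate
22 | nitrile oxide from 21 (C3 as C≡N–O, conjugated with Z C4=C5) | O=C1O[C@@H](/C=C(/C)C#[N+][O-])[C@@H]([C@H](OC(=O)C(C)C)C[C@](C)(O[Si](CC)(CC)CC)C=C)[C@@H]1CSc1ccccc1 | intermediate (not isolated)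
23 | isoxazoline cycloadduct, (1S,6S,7R,8R,10S,11S,4Z), ten-membered carbocycle with C3=N–O–C1 bridge, cis-lactone, C8 isobutyrate, C10 triethylsilyl ether, C13 phenyl sulfide | O=C1O[C@H]2/C=C(/C)C3=NO[C@@H](C3)[C@@](C)(O[Si](CC)(CC)CC)C[C@@H](OC(=O)C(C)C)[C@H]2[C@@H]1CSc1ccccc1 | intermediate
24 | (1S,6S,7R,8R,10S,11S,4Z)-1-hydroxy-3-oxo β-hydroxy enone (C8 isobutyrate, C10 triethylsilyl ether, C13 phenyl sulfide) | O=C1O[C@H]2/C=C(/C)C(=O)C[C@H](O)[C@@](C)(O[Si](CC)(CC)CC)C[C@@H](OC(=O)C(C)C)[C@H]2[C@@H]1CSc1ccccc1 | intermediate
25 | (1S,3S,6S,7R,8R,10S,11S,4Z)-1,3-anti-diol | O=C1O[C@H]2/C=C(/C)[C@@H](O)C[C@H](O)[C@@](C)(O[Si](CC)(CC)CC)C[C@@H](OC(=O)C(C)C)[C@H]2[C@@H]1CSc1ccccc1 | intermediate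
26 | C3 triethylsilyl ether of 25 (C1 hydroxyl free) | O=C1O[C@H]2/C=C(/C)[C@@H](O[Si](CC)(CC)CC)C[C@H](O)[C@@](C)(O[Si](CC)(CC)CC)C[C@@H](OC(=O)C(C)C)[C@H]2[C@@H]1CSc1ccccc1 | intermediate
27 | C1 methanesulfonate of 26 | O=C1O[C@H]2/C=C(/C)[C@@H](O[Si](CC)(CC)CC)C[C@H](OS(C)(=O)=O)[C@@](C)(O[Si](CC)(CC)CC)C[C@@H](OC(=O)C(C)C)[C@H]2[C@@H]1CSc1ccccc1 | intermediate
28 | C1 methanesulfonate with free C3 and C10 hydroxyls (reacts as the C10 alkoxide) | O=C1O[C@H]2/C=C(/C)[C@@H](O)C[C@H](OS(C)(=O)=O)[C@@](C)(O)C[C@@H](OC(=O)C(C)C)[C@H]2[C@@H]1CSc1ccccc1 | intermediate (not isolated)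
29 | (1R,3S,6S,7R,8R,10S,11S,4Z)-1,10-epoxy-3-hydroxy-8-(2-methylpropanoyloxy)-13-(phenylsulfanyl)-11,13-dihydrogermacr-4-en-12,6-olide | O=C1O[C@H]2/C=C(/C)[C@@H](O)C[C@H]3O[C@@]3(C)C[C@@H](OC(=O)C(C)C)[C@H]2[C@@H]1CSc1ccccc1 | intermediate
30 | sulfoxide of 29 (both configurations at sulfur) | O=C1O[C@H]2/C=C(/C)[C@@H](O)C[C@H]3O[C@@]3(C)C[C@@H](OC(=O)C(C)C)[C@H]2[C@@H]1CS(=O)c1ccccc1 | intermediate
31 | CNP0261225.6, (1R,3S,6S,7R,8R,10S,4Z)-1,10-epoxy-3-hydroxy-8-(2-methylpropanoyloxy)germacra-4,11(13)-dien-12,6-olide | C=C1C(=O)O[C@H]2/C=C(/C)[C@@H](O)C[C@H]3O[C@@]3(C)C[C@@H](OC(=O)C(C)C)[C@@H]12 | target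

## Step count and least certain steps

Total steps: 23. Longest linear sequence: 22 (steps 1–8 and 10–23 from 1); step 9 is a one-step branch from 12.

**Step 16 (key step).** Most likely failure: intermolecular capture of the nitrile oxide (furoxan dimerisation, oligomerisation) outpacing the strained ten-membered closure, made worse if the acidic allylic nitro compound isomerises at C4=C5 under base before it is dehydrated. Attack on the wrong face of the vinyl group is the second concern. Fallback, from 21 back to 23: intramolecular silyl nitronate cycloaddition. Me3SiCl and Et3N convert 21 into the trimethylsilyl nitronate F1, a dipole that does not dimerise and can be heated in dilute toluene until it adds across C1=C2 to give the N-(trimethylsilyloxy)isoxazolidine F2. PPTS then eliminates trimethylsilanol and gives 23.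

**Step 7.** Most likely failure: the amine-catalysed addition to a hindered α-silyloxy aldehyde is slow, so base-mediated epimerisation at C8 and loss of silyl groups can compete. Fallback, from 8 back to 10: vinylalumination. Hydroalumination of methyl propiolate with iBu2AlH–HMPA gives the α-aluminated acrylate, which adds to 8 at 0 °C as an organometallic reagent and gives 10 directly. This fallback makes no new compound (F0).

**Step 10.** Most likely failure: acid-promoted dehydration of lactol 13 to 3-methylfuran in the indium medium, which removes the aldehyde partner before it is allylated. Incomplete facial control by C8 is the second concern. Fallback, from 12 and 11 back to 15: an open-chain enal that cannot aromatise.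
- 12 is opened with MeNH(OMe)·HCl/Me3Al to the Z hydroxy Weinreb amide F3.
- F3 is silylated (TESCl, imidazole) to the triethylsilyl ether F4.
- F4 is reduced with iBu2AlH to the Z enal F5.
- Indium coupling of F5 with 11 gives the hydroxy ester F6 and, after PPTS, the lactone F7.
- The primary silyl ether of F7 is cleaved selectively (AcOH/THF/H2O, 0 °C) to give 15.

**Step 13.** Most likely failure: insufficient rate difference between the secondary and the tertiary silyl ether, so that both are lost or the reaction stalls. Fallback, from 17 back to 19: HF·pyridine removes both silyl groups to give the diol F8. Isobutyric anhydride with DMAP acylates only the secondary hydroxyl, giving the tertiary alcohol F9. TESOTf/2,6-lutidine then silylates C10 and gives 19.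

**Step 15.** Most likely failure: attack of nitrite through oxygen (nitrite ester) and silver-assisted ionisation with allylic transposition, together with isomerisation of the acidic product on handling. Fallback, from 19 back to the route at 22 and so to 23: the aldoxime route. Ganem oxidation of the allylic chloride with Me3NO gives the Z enal F10. NH2OH·HCl/pyridine gives the aldoxime F11. MnO2, which leaves aryl sulfides alone, oxidises F11 under dilution to nitrile oxide 22, which closes to 23.

**Step 18.** Most likely failure: the ring conformation prevents the chair-like intramolecular hydride delivery, so the anti selectivity is eroded. Fallback, from 24 back to 25: reagent control. Me3SiCl/imidazole caps the C1 hydroxyl to give the silyl ether F12. Corey–Bakshi–Shibata reduction with the (R)-oxazaborolidine and catecholborane, in which the alkenyl carbon C4 acts as the large group, should give the 3S allylic alcohol F13. Citric acid in MeOH removes the trimethylsilyl group and gives 25.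

## Further compounds

F1 | step 16 | trimethylsilyl nitronate of 21 | O=C1O[C@@H](/C=C(/C)C=[N+]([O-])O[Si](C)(C)C)[C@@H]([C@H](OC(=O)C(C)C)C[C@](C)(O[Si](CC)(CC)CC)C=C)[C@@H]1CSc1ccccc1
F2 | step 16 | N-(trimethylsilyloxy)isoxazolidine cycloadduct (C3 and N unassigned) | O=C1O[C@H]2/C=C(/C)C3N(O[Si](C)(C)C)O[C@@H](C3)[C@@](C)(O[Si](CC)(CC)CC)C[C@@H](OC(=O)C(C)C)[C@H]2[C@@H]1CSc1ccccc1
F0 | step 7 | none | none
F3 | step 10 | (2Z)-4-hydroxy-N-methoxy-N,3-dimethylbut-2-enamide | CON(C)C(=O)/C=C(C)\CO
F4 | step 10 | (2Z)-N-methoxy-N,3-dimethyl-4-(triethylsilyloxy)but-2-enamide | CON(C)C(=O)/C=C(C)\CO[Si](CC)(CC)CC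
F5 | step 10 | (2Z)-3-methyl-4-(triethylsilyloxy)but-2-enal | O=C/C=C(C)\CO[Si](CC)(CC)CC
F6 | step 10 | Barbier hydroxy ester, C3 triethylsilyl ether of 14 | COC(=O)C(=C)[C@@H]([C@@H](O)/C=C(/C)CO[Si](CC)(CC)CC)[C@H](O[Si](CC)(CC)CC)C[C@](C)(O[Si](CC)(CC)CC)C=C
F7 | step 10 | cis-lactone, C3 triethylsilyl ether of 15 | C=C1C(=O)O[C@@H](/C=C(/C)CO[Si](CC)(CC)CC)[C@H]1[C@H](O[Si](CC)(CC)CC)C[C@](C)(O[Si](CC)(CC)CC)C=C
F8 | step 13 | C8,C10-diol from 17 | O=C1O[C@@H](/C=C(/C)CCl)[C@@H]([C@H](O)C[C@](C)(O)C=C)[C@@H]1CSc1ccccc1
F9 | step 13 | C8 isobutyrate with free C10 hydroxyl | O=C1O[C@@H](/C=C(/C)CCl)[C@@H]([C@H](OC(=O)C(C)C)C[C@](C)(O)C=C)[C@@H]1CSc1ccccc1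
F10 | step 15 | Z enal (C3 aldehyde) from 19 | O=C1O[C@@H](/C=C(/C)C=O)[C@@H]([C@H](OC(=O)C(C)C)C[C@](C)(O[Si](CC)(CC)CC)C=C)[C@@H]1CSc1ccccc1
F11 | step 15 | aldoxime of F10 | O=C1O[C@@H](/C=C(/C)C=NO)[C@@H]([C@H](OC(=O)C(C)C)C[C@](C)(O[Si](CC)(CC)CC)C=C)[C@@H]1CSc1ccccc1
F12 | step 18 | C1 trimethylsilyl ether of 24 | O=C1O[C@H]2/C=C(/C)C(=O)C[C@H](O[Si](C)(C)C)[C@@](C)(O[Si](CC)(CC)CC)C[C@@H](OC(=O)C(C)C)[C@H]2[C@@H]1CSc1ccccc1
F13 | step 18 | (3S) allylic alcohol, C1 trimethylsilyl ether of 25 | O=C1O[C@H]2/C=C(/C)[C@@H](O)C[C@H](O[Si](C)(C)C)[C@@](C)(O[Si](CC)(CC)CC)C[C@@H](OC(=O)C(C)C)[C@H]2[C@@H]1CSc1ccccc1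
A1 | alternative 1 | (Z,Z)-cyclodecadiene-3,8-dione | O=C1C/C(C)=C\CC(=O)/C(C)=C\[C@H](O[Si](C)(C)C(C)(C)C)[C@@H]1C(=C)COCc1ccc(OC)cc1
A2 | alternative 1 | bicyclic ring-fusion diol (carbinol configurations open) | OC12CC(C)=CCC1(O)C(C)=C[C@H](O[Si](C)(C)C(C)(C)C)[C@@H]2C(=C)COCc1ccc(OC)cc1
A3 | alternative 2 | 1(10)-deoxy target (cis,cis-diene) | C=C1C(=O)O[C@H]2/C=C(/C)[C@@H](O)C/C=C(/C)C[C@@H](OC(=O)C(C)C)[C@@H]12
A4 | alternative 2 | seco C3 aldehyde with Z C4 vinyl iodide | C=C1C(=O)O[C@@H](/C=C(/C)I)[C@H]1[C@H](OC(=O)C(C)C)C/C(C)=C\CC=O
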